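**Retrosynthetic overview**

1. Ring labels: A is the dimethoxybenzo ring, C the dihydropyran ring, B the quinone ring, numbered C1(=O), C2(chromanyl), C3(H), C4(=O), C5(OMe), C6(OMe). Endgame: quinone ⇐ 4-methoxyphenol ⇐ (Baeyer–Villiger) benzaldehyde ⇐ (O-methylation) 6-chromanyl-2,4-dihydroxy-3-methoxybenzaldehyde. This last compound is ring B as an arene with a removable formyl group on C1.
2. Key disconnection: C2–C3 and C1–C6 of ring B. Both bonds form in one Diels–Alder/aromatisation between a chromanyl-propynal (C1 and C2, formyl as activator) and 1,2-dimethoxy-1,3-bis(trimethylsilyloxy)buta-1,3-diene (C6, C5, C4, C3).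
3. Enabling feature: C6(O)–C5(O)–C4(O)–C3(H) of ring B is an unbroken run of three oxygenated carbons ending in a CH. This is the chain ester C / C2 / ketone C / CH3 of methyl 2-methoxyacetoacetate. The C3(H)/C2(alkyl) pair matches the nucleophilic CH2 terminus of the diene and the β-carbon of an ynal. C1 lies para to the C4 oxygen, so the formyl group can be exchanged for the second quinone oxygen.
4. Ynal ⇐ Corey–Fuchs/formylation of (R)-chroman-3-carbaldehyde ⇐ (S)-chroman-3-ylmethanol, whose C3 stereocentre is set by asymmetric hydrogenation of the 2H-chromen-3-ylmethanol. Diene ⇐ methyl 2-methoxyacetoacetate ⇐ methyl methoxyacetate + acetyl chloride.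
5. Ring order: A is bought, C is closed first (oxa-Michael/aldol condensation with acrolein), and B is built last.

Key step: step 9

The P,N ligand has to deliver hydrogen to the face of 4 that gives (S)-5. The ligand enantiomer that does so is assigned by a trial run.

**Route**

Step 1
Reactants: 1 2-hydroxy-4,5-dimethoxybenzaldehyde; 2 acrolein
Product: 3 6,7-dimethoxy-2H-chromene-3-carbaldehyde
Conditions: K2CO3, 1,4-dioxane, reflux
Reagents that add atoms: none
Why: Oxa-Michael addition of the phenoxide to acrolein followed by intramolecular aldol condensation onto the aryl aldehyde is the standard one-pot entry to 2H-chromene-3-carbaldehydes and closes the six-membered ring C with loss of water.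

Step 2
Reactants: 3 6,7-dimethoxy-2H-chromene-3-carbaldehyde
Product: 4 (6,7-dimethoxy-2H-chromen-3-yl)methanol
Conditions: NaBH4, MeOH/THF, 0 °C
Reagents that add atoms: none
Why: 1,2-Reduction of a conjugated aldehyde by NaBH4 at low temperature is fast and should leave the trisubstituted C3=C4 bond and the aryl ethers untouched.

Step 3
Reactants: 4 (6,7-dimethoxy-2H-chromen-3-yl)methanol
Product: 5 [(3S)-6,7-dimethoxy-3,4-dihydro-2H-chromen-3-yl]methanol
Conditions: [Ir(cod)(tBu-PHOX)][B(3,5-(CF3)2C6H3)4] (1 mol %, as whichever enantiomer delivers (S)-5), H2 (50 bar), CH2Cl2, rt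
Reagents that add atoms: none
Why: Iridium–P,N-catalysed asymmetric hydrogenation of a trisubstituted 3-aryl-2-substituted allylic alcohol (4 is the cyclic analogue of the standard test olefin (E)-2-methyl-3-phenylprop-2-en-1-ol), in which the chiral ligand pocket distinguishes the two faces of C3=C4 and syn delivery of H2 sets C3 as S.

Step 4
Reactants: 5 [(3S)-6,7-dimethoxy-3,4-dihydro-2H-chromen-3-yl]methanol
Product: 6 (3R)-6,7-dimethoxy-3,4-dihydro-2H-chromene-3-carbaldehyde
Conditions: TEMPO (cat.), PhI(OAc)2, CH2Cl2, rt; used at once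
Reagents that add atoms: none
Why: The oxoammonium (TEMPO) oxidation stops at the aldehyde and is base-free, so the α-stereocentre of this β-aryloxy aldehyde should neither enolise nor be lost by retro-oxa-Michael opening of ring C (the descriptor changes to R only through CIP priorities).

Step 5
Reactants: 6 (3R)-6,7-dimethoxy-3,4-dihydro-2H-chromene-3-carbaldehyde
Product: 7 (3S)-3-(2,2-dibromoethenyl)-6,7-dimethoxy-3,4-dihydro-2H-chromene
Conditions: CBr4, PPh3, CH2Cl2, 0 °C (ylide preformed), then 6, −20 to 0 °C
Reagents that add atoms: carbon tetrabromide, BrC(Br)(Br)Br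
Why: The first stage of the Corey–Fuchs homologation, a Wittig-type dibromo-olefination with preformed Ph3P=CBr2, needs no added base and should therefore preserve the configuration at C3.

Step 6
Reactants: 7 (3S)-3-(2,2-dibromoethenyl)-6,7-dimethoxy-3,4-dihydro-2H-chromene
Product: 9 3-[(3S)-6,7-dimethoxy-3,4-dihydro-2H-chromen-3-yl]prop-2-ynal, via lithium acetylide 8 (not isolated)
Conditions: n-BuLi (2.05 equiv), THF, −78 °C; DMF, −78 to 0 °C; inverse quench into cold aq KH2PO4/MTBE
Reagents that add atoms: N,N-dimethylformamide, CN(C)C=O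
Why: In the second stage of the Corey–Fuchs reaction, dehydrobromination and Li–Br exchange at −78 °C should outrun ortho-lithiation of ring A, the acetylide is formylated by DMF, and the inverse acidic quench keeps the liberated amine from adding to the ynal.

Step 7
Reactants: 10 methyl methoxyacetate; 11 acetyl chloride
Product: 13 methyl 2-methoxy-3-oxobutanoate (racemic and enolisable), via lithium enolate 12 (not isolated)
Conditions: LiN(iPr)2 (2 equiv), 10 (2 equiv), THF, −78 °C; 11 (1 equiv), −78 °C; aq NH4Cl
Reagents that add atoms: none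
Why: This is a crossed Claisen C-acylation of a preformed lithium ester enolate with an acid chloride, in which the second equivalent of enolate takes up the acidic proton of the β-keto ester.

Step 8
Reactants: 13 methyl 2-methoxy-3-oxobutanoate
Product: 15 1,2-dimethoxy-1,3-bis(trimethylsilyloxy)buta-1,3-diene (E/Z mixture at the ketene acetal), via mono-silyl enol ether 14 (not isolated)
Conditions: TMSOTf (2.2 equiv), Et3N (2.5 equiv), Et2O, 0 °C to rt; salt layer removed, used crude
Reagents that add atoms: trimethylsilyl trifluoromethanesulfonate, C[Si](C)(C)OS(=O)(=O)C(F)(F)F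
Why: Exhaustive enol silylation of a β-keto ester (conjugated enol ether first, then γ-deprotonation) is the standard one-pot route to 1-alkoxy-1,3-bis(silyloxy)butadienes, and the ketene acetal geometry does not matter because that carbon becomes aromatic.

Step 9
Reactants: 9 3-[(3S)-6,7-dimethoxy-3,4-dihydro-2H-chromen-3-yl]prop-2-ynal; 15 1,2-dimethoxy-1,3-bis(trimethylsilyloxy)buta-1,3-diene
Product: 17 6-[(3S)-6,7-dimethoxy-3,4-dihydro-2H-chromen-3-yl]-2,4-dihydroxy-3-methoxybenzaldehyde, via cyclohexadiene cycloadduct 16 (not isolated)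
Conditions: 15 (2.5 equiv), toluene, 80 °C, argon, sealed tube; then 1 M HCl/THF, rt
Reagents that add atoms: none
Why: This is a normal-electron-demand Diels–Alder reaction of a vinylketene acetal with an acetylenic aldehyde followed by aromatisation, the known resorcinol synthesis from 1-alkoxy-1,3-bis(silyloxy)butadienes and alkynyl carbonyl dienophiles: the CH2 terminus of 15 bonds to the alkyne carbon bearing the chromanyl group (C3–C2 of ring B) and the ketene acetal carbon bonds to the formyl-bearing alkyne carbon (C6–C1), giving 1,4-cyclohexadiene 16. Ring B is closed by a suprafacial [4π+2π] cycloaddition that is concerted but strongly asynchronous, and in the stepwise limit it is a vinylogous Mukaiyama–Michael addition followed by 6-exo-trig closure of the allenolate carbon onto the silylated ester carbon, which leads to the same adduct. Dilute acid then removes both silyl groups, the hemiketal at C6 expels methanol and the dienone enolises, so that all six carbons of ring B, three of its C–O bonds, its C–H and its C–alkyl bond are placed in one operation. The regioselectivity that is needed is secured by polarity: three donor oxygens (two on C1 and one on C3 of the diene) put the largest HOMO coefficient on the unhindered CH2 terminus and outweigh the single cross-conjugated 2-OMe group, while the formyl group puts the largest LUMO coefficient on the β-alkyne carbon. Chemoselectivity for C≡C over C=O is secured by leaving out any Lewis acid, without which hetero-Diels–Alder or aldol attack on the aldehyde should be slow. The only new stereocentre, the ketal carbon of 16, forms as a mixture and is erased on aromatisation, and C3 of ring C is untouched because no base is present that could deprotonate the propargylic position.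

Step 10
Reactants: 17 6-[(3S)-6,7-dimethoxy-3,4-dihydro-2H-chromen-3-yl]-2,4-dihydroxy-3-methoxybenzaldehyde
Product: 18 6-[(3S)-6,7-dimethoxy-3,4-dihydro-2H-chromen-3-yl]-2,3,4-trimethoxybenzaldehyde
Conditions: MeI (excess), K2CO3, DMF, 40 °C
Reagents that add atoms: iodomethane, CI
Why: Williamson O-methylation of both phenols in warm DMF should overcome the hydrogen bond of the OH next to the formyl group, and the benzylic stereocentre carries no acidic hydrogen.

Step 11
Reactants: 18 6-[(3S)-6,7-dimethoxy-3,4-dihydro-2H-chromen-3-yl]-2,3,4-trimethoxybenzaldehyde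
Product: 20 6-[(3S)-6,7-dimethoxy-3,4-dihydro-2H-chromen-3-yl]-2,3,4-trimethoxyphenol, via aryl formate 19 (not isolated)
Conditions: mCPBA (1.2 equiv), CH2Cl2, 0 °C to rt; aq NaHCO3 wash; crude in MeOH, K2CO3 (cat.), rt
Reagents that add atoms: 3-chloroperoxybenzoic acid, OOC(=O)c1cccc(Cl)c1
Why: In the Baeyer–Villiger (Dakin-type) oxidation of a 2,4-dialkoxybenzaldehyde the electron-rich aryl group migrates in preference to hydride, and mild methanolysis of the formate removes the activating carbon and leaves the C1 oxygen of ring B.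

Step 12
Reactants: 20 6-[(3S)-6,7-dimethoxy-3,4-dihydro-2H-chromen-3-yl]-2,3,4-trimethoxyphenol
Product: 22 target, via quinone hemiketal 21 (not isolated)
Conditions: PhI(OAc)2 (1.1 equiv), MeCN/H2O (2:1), 0 °C
Reagents that add atoms: water, O
Why: In the trivalent-iodine oxidation of a 4-methoxyphenol in aqueous acetonitrile, the iodane binds the free OH, water adds at the para carbon and the hemiketal loses methanol to give the p-quinone, while ring A has no OH to bind the iodane and the cold neutral medium leaves C3 alone.

**Compound list**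

1 | 2-hydroxy-4,5-dimethoxybenzaldehyde | COc1cc(O)c(C=O)cc1OC | starting material
2 | acrolein | C=CC=O | starting material
3 | 6,7-dimethoxy-2H-chromene-3-carbaldehyde | O=CC1=Cc2cc(OC)c(OC)cc2OC1 | intermediate
4 | (6,7-dimethoxy-2H-chromen-3-yl)methanol | OCC1=Cc2cc(OC)c(OC)cc2OC1 | intermediate
5 | [(3S)-6,7-dimethoxy-3,4-dihydro-2H-chromen-3-yl]methanol | OC[C@H]1COc2cc(OC)c(OC)cc2C1 | intermediate
6 | (3R)-6,7-dimethoxy-3,4-dihydro-2H-chromene-3-carbaldehyde | O=C[C@H]1COc2cc(OC)c(OC)cc2C1 | intermediate
7 | (3S)-3-(2,2-dibromoethenyl)-6,7-dimethoxy-3,4-dihydro-2H-chromene | BrC(Br)=C[C@H]1COc2cc(OC)c(OC)cc2C1 | intermediate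
8 | lithium [(3S)-6,7-dimethoxy-3,4-dihydro-2H-chromen-3-yl]acetylide | [Li]C#C[C@H]1COc2cc(OC)c(OC)cc2C1 | intermediate
9 | 3-[(3S)-6,7-dimethoxy-3,4-dihydro-2H-chromen-3-yl]prop-2-ynal | O=CC#C[C@H]1COc2cc(OC)c(OC)cc2C1 | intermediate
10 | methyl methoxyacetate | COCC(=O)OC | starting material
11 | acetyl chloride | CC(=O)Cl | starting material
12 | lithium enolate of methyl methoxyacetate | [Li]OC(OC)=COC | intermediate
13 | methyl 2-methoxy-3-oxobutanoate (racemic) | CC(=O)C(OC)C(=O)OC | intermediate
14 | methyl 2-methoxy-3-(trimethylsilyloxy)but-2-enoate | COC(=O)C(OC)=C(C)O[Si](C)(C)C | intermediate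
15 | 1,2-dimethoxy-1,3-bis(trimethylsilyloxy)buta-1,3-diene | C=C(O[Si](C)(C)C)C(OC)=C(OC)O[Si](C)(C)C | intermediate
16 | 2-[(3S)-6,7-dimethoxy-3,4-dihydro-2H-chromen-3-yl]-5,6-dimethoxy-4,6-bis(trimethylsilyloxy)cyclohexa-1,4-diene-1-carbaldehyde (mixture at C6) | O=CC1=C([C@H]2COc3cc(OC)c(OC)cc3C2)CC(O[Si](C)(C)C)=C(OC)C1(OC)O[Si](C)(C)C | intermediate
17 | 6-[(3S)-6,7-dimethoxy-3,4-dihydro-2H-chromen-3-yl]-2,4-dihydroxy-3-methoxybenzaldehyde | O=Cc1c(O)c(OC)c(O)cc1[C@H]2COc3cc(OC)c(OC)cc3C2 | intermediate
18 | 6-[(3S)-6,7-dimethoxy-3,4-dihydro-2H-chromen-3-yl]-2,3,4-trimethoxybenzaldehyde | O=Cc1c(OC)c(OC)c(OC)cc1[C@H]2COc3cc(OC)c(OC)cc3C2 | intermediate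
19 | 6-[(3S)-6,7-dimethoxy-3,4-dihydro-2H-chromen-3-yl]-2,3,4-trimethoxyphenyl formate | O=COc1c(OC)c(OC)c(OC)cc1[C@H]2COc3cc(OC)c(OC)cc3C2 | intermediate
20 | 6-[(3S)-6,7-dimethoxy-3,4-dihydro-2H-chromen-3-yl]-2,3,4-trimethoxyphenol | Oc1c(OC)c(OC)c(OC)cc1[C@H]2COc3cc(OC)c(OC)cc3C2 | intermediate
21 | 6-[(3S)-6,7-dimethoxy-3,4-dihydro-2H-chromen-3-yl]-4-hydroxy-2,3,4-trimethoxycyclohexa-2,5-dien-1-one (mixture at C4) | O=C1C(OC)=C(OC)C(O)(OC)C=C1[C@H]2COc3cc(OC)c(OC)cc3C2 | intermediate
22 | 2-[(3S)-6,7-dimethoxy-3,4-dihydro-2H-chromen-3-yl]-5,6-dimethoxycyclohexa-2,5-diene-1,4-dione | COC1=C(OC)C(=O)C([C@H]2COc3cc(OC)c(OC)cc3C2)=CC1=O | target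

**Step count**

Total step count: 12.
Longest linear sequence: 10 (steps 1–6 and 9–12).

**Steps most likely to fail**

Step 9. The diene terminus may attack the formyl group (vinylogous aldol or hetero-Diels–Alder pathway). Alternatively, cycloaddition at the β-branched alkyne may be so slow that the diene is lost by hydrolysis or silyl migration. The fallback sets out from 7 and builds ring B by a cyclobutenone ring expansion instead of a cycloaddition. Treatment of 7 with n-BuLi in THF at −78 °C gives acetylide 8. This is added to commercial dimethyl squarate to give 4-{[(3S)-6,7-dimethoxy-3,4-dihydro-2H-chromen-3-yl]ethynyl}-4-hydroxy-2,3-dimethoxycyclobut-2-en-1-one F1. Thermolysis of F1 in refluxing p-xylene (Moore rearrangement: 4π ring opening to the alkynyl vinylketene, closure to the six-membered diradical, hydrogen transfer) should give the quinone directly. The fallback comes back to the route at 22.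

Step 3. Facial discrimination may be insufficient. The acidic iridium hydrides may also ionise or isomerise the electron-rich cinnamyl-type allylic alcohol. The fallback sets out from 3 and moves the stereo-defining event to a carboxylate-directed hydrogenation of a crystalline acid. Pinnick oxidation (NaClO2, NaH2PO4, 2-methylbut-2-ene, tBuOH/H2O) gives 6,7-dimethoxy-2H-chromene-3-carboxylic acid F2. Hydrogenation with Ru(OAc)2[(S)-BINAP] (ligand configuration assumed; should a trial run show the opposite sense, (R)-BINAP is used) under H2 in MeOH gives (3R)-6,7-dimethoxy-3,4-dihydro-2H-chromene-3-carboxylic acid F3. The enantiomeric purity of F3 can be raised by recrystallisation. Reduction with BH3·SMe2 in THF comes back to the route at 5.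

Step 12. Ring A is a hydroquinone diether through O1 and the 6-OMe group and may be over-oxidised. Water may also attack at the wrong ring position. The fallback sets out from 17 and avoids both the extra methyl group and the iodane.

- Dakin oxidation (H2O2, aq NaOH, THF, 0 °C, argon) gives 6-[(3S)-6,7-dimethoxy-3,4-dihydro-2H-chromen-3-yl]-3-methoxybenzene-1,2,4-triol F4.
- This very easily oxidised triol is taken with Ag2O in Et2O to 5-[(3S)-6,7-dimethoxy-3,4-dihydro-2H-chromen-3-yl]-3-hydroxy-2-methoxycyclohexa-2,5-diene-1,4-dione F5.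
- O-methylation of the acidic hydroxyquinone with Me3SiCHN2 in toluene/MeOH comes back to the route at 22.

**Further compounds**

F1 | step 9 | 4-{[(3S)-6,7-dimethoxy-3,4-dihydro-2H-chromen-3-yl]ethynyl}-4-hydroxy-2,3-dimethoxycyclobut-2-en-1-one (mixture at the carbinol carbon) | COC1=C(OC)C(O)(C#C[C@H]2COc3cc(OC)c(OC)cc3C2)C1=O
F2 | step 3 | 6,7-dimethoxy-2H-chromene-3-carboxylic acid | OC(=O)C1=Cc2cc(OC)c(OC)cc2OC1
F3 | step 3 | (3R)-6,7-dimethoxy-3,4-dihydro-2H-chromene-3-carboxylic acid | OC(=O)[C@H]1COc2cc(OC)c(OC)cc2C1
F4 | step 12 | 6-[(3S)-6,7-dimethoxy-3,4-dihydro-2H-chromen-3-yl]-3-methoxybenzene-1,2,4-triol | Oc1c(O)c(OC)c(O)cc1[C@H]2COc3cc(OC)c(OC)cc3C2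
F5 | step 12 | 5-[(3S)-6,7-dimethoxy-3,4-dihydro-2H-chromen-3-yl]-3-hydroxy-2-methoxycyclohexa-2,5-diene-1,4-dione | COC1=C(O)C(=O)C([C@H]2COc3cc(OC)c(OC)cc3C2)=CC1=O
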